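The runs were computed with constants of no real substance, noise included.

**Late readings.** By 80.0 s the cedar run reads 48.0% left-handed product and 7.7% right-handed product. I must decide whether the next flask, run to 4.0 min, keeps 0.098 mol% of racemization catalyst or gets a new charge.

in all of them: free catalyst 2 mol%; racemization catalyst 0.098 mol%

|  | left-handed substrate | right-handed substrate | coupling partner | remark | time |
|---|---|---|---|---|---|
| cedar | 5 mM | 5 mM | 3 equiv | the very flask that is asked about, followed so far |  |
| flask | 5.0 mM | 5.0 mM | 3.00 equiv |  | 4.0 min |

cedar run (percent of the left-handed substrate and right-handed substrate together charged)

| time / s | left-handed product / % | right-handed product / % |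
|---|---|---|
| 10.0 | 12.1 | 0.5 |
| 12.0 | 12.7 | 1.6 |
| 20.0 | 18.3 | 4.0 |
| 30.0 | 26.2 | 0.8 |
| 50.0 | 37.8 | 5.5 |
| 80.0 | 48.0 | 7.7 |

(standard deviation of a reading: 1 percentage point)

- free catalyst is single-handed; left-handed substrate and right-handed substrate are mirror images of each other, charged as a racemate, each of them at the stated concentration
- steps thought possible: coupling partner + racemization catalyst -> spent catalyst B; free catalyst -> spent catalyst A; coupling partner + free catalyst + right-handed substrate -> free catalyst + right-handed product; left-handed substrate + racemization catalyst <-> right-handed substrate + racemization catalyst; coupling partner + free catalyst + left-handed substrate -> free catalyst + left-handed product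
- an excess is the difference of the two amounts in percent of their sum
- an excess is below zero if the other one leads

- left-handed product and right-handed product together, in percent of the left-handed substrate and right-handed substrate charged together, at 4.0 min
- excess of left-handed product over right-handed product in the product at 4.0 min
- whether the exchange between left-handed substrate and right-handed substrate keeps pace with the reaction: how far the product's excess at 4.0 min gets from its value without exchange to its value with instant exchange (above 80% keeps pace, below 20% hardly takes part, else lags behind)

**The feed.** Each product formed uses up coupling partner, so [coupling partner] falls during the cedar run, and I expect the share of left-handed substrate taken in equal times to fall with it, unless something feeds that substrate. Counted without exchange, the cedar run uses 52.4% of its left-handed substrate in the first 30.0 s. But it uses 83.6% of the remainder between 50.0 s and 80.0 s, a larger share. So I read the right-handed substrate as feeding the left-handed one.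

**The ratio.** If exchange holds the two substrates level, every cedar reading shows one ratio, so I sum all 6. My selectivity factor as read, summed left-handed product over summed right-handed product, is 7.72, from readings good to 1 percentage point. The ratio less one, over the ratio plus one, gives an excess of 77.1%. I leave the recipe as it stands and commit to that excess.

**The forecast.** The forecast gives 78% of product, an excess of 57%, and an exchange that lags behind, on the grounds that “the observed 48% suggests a modest feed”. My excess differs: it stands higher.

**The result.** coupling partner + racemization catalyst → spent catalyst B (k = 0.720 /M/s); free catalyst → spent catalyst A (k = 0.00200 /s); coupling partner + free catalyst + right-handed substrate → free catalyst + right-handed product (k = 2100 /M²/s); left-handed substrate + racemization catalyst ⇌ right-handed substrate + racemization catalyst, rate k4*[racemization catalyst]*[left-handed substrate] forward; the back reaction follows from the equilibrium constant (k = 16000 /M/s); coupling partner + free catalyst + left-handed substrate → free catalyst + left-handed product (k = 17000 /M²/s)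

The flask gives 80.2% of product and an excess of 75.2%, and its exchange keeps pace, getting 91% of the way. At 4.00 min the flask holds 8.95% left-handed and 10.8% right-handed substrate, and its products stand in the ratio 7.07, against 7.72 as read. The neighbouring flask, charged with 0.750 equiv of coupling partner, ends with 35.4% and 35.7% of the two substrates, again level, so the ratio as read gives 77.1%. That neighbouring flask shows an excess of 77.6%, at 28.9% of product, with 23.0% of its coupling partner left.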